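The runs come from a simulation with constants of no real substance; scatter was added.

**The trap.** The north-west run tempts me to extend its straight target line. Target climbs from 1.1% at 5.00 min to 10.7% at 90.0 min, a slope of 0.0678 /h of the charge, while starting material stays near 64.6%. I freeze that share and c(catalyst), which makes the making step pseudo-first-order in starting material, so the slope in percent carries to a flask at 50 °C with that share and catalyst. Sunday's has the north-west c(catalyst) and temperature, and charges 66.7% of its pool as starting material. Over 5.0 h the slope gives 33.9%, the straight-line ceiling: the target made at the frozen slope with nothing lost. The dormant form, over-reaction product and side product each pull against it, so I commit to Sunday's ending under it.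

| flask | starting material | other conformer | catalyst | temperature | remark | time |
|---|---|---|---|---|---|---|
| north-west | 0.020 M | 15 mM | 100 µM | 50 °C | run made earlier |  |
| Sunday's | 0.020 M | 10.0 mM | 100 µM | 50 °C |  | 5.0 h |
| Monday's | 0.020 M | 10.0 mM | 100 µM | 80 °C |  | 5.0 h |

north-west run (percent of the starting material and other conformer together charged)

| time / min | target / % | starting material / % |
|---|---|---|
| 5.00 | 1.1 | 59.6 |
| 15.0 | 2.0 | 63.9 |
| 25.0 | 1.6 | 64.6 |
| 40.0 | 4.4 | 67.9 |
| 50.0 | 6.5 | 66.3 |
| 80.0 | 7.8 | 62.3 |
| 90.0 | 10.7 | 63.1 |

(readings scatter by 1 percentage point)

- a species is counted by the starting material in it: one side product counts as two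
- the analysis behind the earlier runs scatters by 1 percentage point, standard deviation
- what may be going on: catalyst <-> dormant form; catalyst + other conformer -> catalyst + isomer of the product; target -> over-reaction product; starting material <-> other conformer; starting material + target -> side product; starting material + catalyst -> catalyst + target
- in a conversion other conformer counts as not yet reacted
- the earlier runs do not show what temperature does; that part of a forecast is a guess

1. the best flask by amount of target, in percent of the starting material and other conformer together charged; "all alike" if 1.5 percentage points covers them all (Sunday's / Monday's / all alike)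
2. amount of target at the end, in percent of the starting material and other conformer together charged, Sunday's
3. amount of target at the end, in percent of the starting material and other conformer together charged, Monday's

**Turned round.** With Sunday's under its ceiling, Monday's comes out best if it keeps a third of its charge as target. The earlier runs do not show what temperature does. What has to hold is that use of target does not outrun its making at 80 °C, over 3.33 times the span of the readings. So for Monday's I have a test, not a number.

**The forecast.** It says Monday's, with 24% (15% to 33%) for Sunday's and 45% (18% to 70%) for Monday's, “guessing a ninefold rate rise”.

**The flasks.** Sunday's holds 14.9%, at 44.0% of its ceiling, and Monday's holds 1.26%, far under the test; the best is Sunday's.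

    catalyst ⇌ dormant form (K = 1.40, k = 0.220 /h, Ea = 111 kJ/mol, ΔH = −13.0 kJ/mol)
    catalyst + other conformer → catalyst + isomer of the product (k = 3000 /M/h, Ea = 49.0 kJ/mol)
    target → over-reaction product (k = 0.200 /h, Ea = 95.0 kJ/mol)
    starting material ⇌ other conformer (K = 0.270, k = 0.480 /h, Ea = 112 kJ/mol, ΔH = −75.0 kJ/mol)
    starting material + target → side product (k = 1.40 /M/h, Ea = 69.0 kJ/mol)
    starting material + catalyst → catalyst + target (k = 1400 /M/h, Ea = 54.0 kJ/mol)
    (constants at 50 °C)

**Made against used.** In Sunday's, target is made 2.42 times as fast as it is used at 1.75 h. At 5.00 h that ratio is 0.934, so target has stopped gaining.

**Second flask.** The neighbour of Sunday's has a quarter of the catalyst, 2.5 × 10⁻⁵ M, so its ceiling is 8.47%. It gives 4.72%, under that ceiling.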